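**Retrosynthetic overview**

- The route rests on one feature: counting the chain from the benzylic carbon, C1 can be the carbonyl carbon of vanillin, and tying C1 to the C5 oxygen makes C1–C5 plus that oxygen a temporary tetrahydropyran. On this ring the C3 oxygen cis to the C5 nonyl group corresponds to the 3,5-anti diol of the open chain.
- Last disconnection: the benzylic C1–O bond of an all-cis 2-aryl-6-nonyltetrahydropyran-4-ol, cut by hydrogenolysis after the phenol is freed.
- Key disconnection: Prins cyclisation (C1–O, C1–C2, C3–O) of (S)-tridec-1-en-4-ol with O-tosylvanillin. This closes the only ring the route builds, and that ring is opened again at the end.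
- The homoallylic alcohol comes from decanal by catalytic asymmetric allylation; the aldehyde comes from vanillin and tosyl chloride.

Key step: step 3

Remark on numbering: chain positions C1–C5 count from the benzylic carbon. Ring locants are O1, C2 (aryl, chain C1), C4 (oxygenated, chain C3) and C6 (nonyl, chain C5).

**Step 1**
Reactants: 1 decanal; 2 allyltributylstannane
Product: 3 (S)-tridec-1-en-4-ol
Conditions: (R)-BINOL (20 mol %), Ti(OiPr)4 (10 mol %), 4 Å MS, CH2Cl2, −20 °C; aq. NaHCO3
Reagents that add atoms: allyltributylstannane (compound 2), C=CC[Sn](CCCC)(CCCC)CCCC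
Why: Keck asymmetric allylation, in which the titanium–(R)-BINOL Lewis acid binds the aldehyde and should direct allyl transfer from tin to its Re face, setting the (S)-carbinol (allyl outranks nonyl).

**Step 2**
Reactants: 4 vanillin; 5 p-toluenesulfonyl chloride
Product: 6 4-formyl-2-methoxyphenyl 4-methylbenzenesulfonate (O-tosylvanillin)
Conditions: K2CO3, acetone, reflux
Reagents that add atoms: p-toluenesulfonyl chloride (compound 5), Cc1ccc(S(=O)(=O)Cl)cc1
Why: O-sulfonylation of the phenoxide, which leaves the aldehyde untouched and makes the arene electron-poor for the acid step that follows.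

**Step 3**
Reactants: 3 (S)-tridec-1-en-4-ol; 6 O-tosylvanillin
Product: 8 (2S,4R,6S)-2-[3-methoxy-4-(tosyloxy)phenyl]-6-nonyltetrahydro-2H-pyran-4-yl trifluoroacetate (all-cis), via oxocarbenium ion 7 (not isolated)
Conditions: TFA (10 equiv), CH2Cl2, 0 °C → rt; evaporate with toluene, use crude
Reagents that add atoms: trifluoroacetic acid, OC(=O)C(F)(F)F
Why: Alcohol 3 and aldehyde 6 form a hemiacetal (C1–O) that ionises in TFA to the (E)-aryl oxocarbenium ion 7; its terminal alkene carbon attacks the oxocarbenium carbon (C1–C2) and trifluoroacetate captures the resulting secondary cation (C3–O), which is a Prins cyclisation of the kind known for homoallylic alcohols and aromatic aldehydes. The tetrahydropyran closes in a 6-endo-trig mode through a chair transition state. The C1 stereocentre follows from the (E)-oxocarbenium geometry, which places the aryl group equatorial, and the C3 stereocentre from equatorial capture of the chair cation in which the nonyl group of the existing C5 carbinol is equatorial, so all three substituents should end up cis. The selectivity the route needs is only this 1,3-induction from C5 to C3 (ring cis, open-chain anti); the C1 configuration is of no consequence because that carbon ends as CH2. The sulfonate keeps the arene electron-poor, so the conjugated oxocarbenium ion should cyclise rather than exchange partners by 2-oxonia-Cope rearrangement, and the benzylic C–O bond of 8 should not ionise in TFA, which protects the C5 configuration.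

**Step 4**
Reactants: 8 all-cis tetrahydropyranyl trifluoroacetate
Product: 9 (2S,4R,6S)-2-(4-hydroxy-3-methoxyphenyl)-6-nonyltetrahydro-2H-pyran-4-ol
Conditions: KOH (excess), 1,4-dioxane–H2O, 80 °C; then aq. HCl to pH 4
Reagents that add atoms: none
Why: Saponification, in which hydroxide cleaves the labile trifluoroacetate at the acyl carbon and the aryl sulfonate at sulfur, so both carbinol C–O bonds and their configurations stay intact (epimerisation at the benzylic carbon would be harmless).

**Step 5**
Reactants: 9 all-cis 2-aryl-6-nonyltetrahydropyran-4-ol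
Product: 10 (3S,5S)-1-(4-hydroxy-3-methoxyphenyl)tetradecane-3,5-diol (target)
Conditions: H2 (3 bar), 10% Pd/C, EtOH, HCl (cat.), rt
Reagents that add atoms: none
Why: Acid-assisted catalytic hydrogenolysis of a benzylic ether, in which protonation of the ring oxygen and the para-hydroxy group weaken the C1–O bond so that palladium cleaves it, while the non-benzylic C3 and C5 carbinols are not touched.

**Compound list**

1 | decanal | CCCCCCCCCC=O | starting material
2 | allyltributylstannane | C=CC[Sn](CCCC)(CCCC)CCCC | starting material
3 | (S)-tridec-1-en-4-ol | CCCCCCCCC[C@H](O)CC=C | intermediate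
4 | vanillin (4-hydroxy-3-methoxybenzaldehyde) | O=Cc1ccc(O)c(OC)c1 | starting material
5 | p-toluenesulfonyl chloride | Cc1ccc(S(=O)(=O)Cl)cc1 | starting material
6 | 4-formyl-2-methoxyphenyl 4-methylbenzenesulfonate | O=Cc1ccc(OS(=O)(=O)c2ccc(C)cc2)c(OC)c1 | intermediate
7 | (E)-oxocarbenium ion from 3 and 6, as its trifluoroacetate ion pair (not isolated) | CCCCCCCCC[C@@H](CC=C)/[O+]=C/c1ccc(OS(=O)(=O)c2ccc(C)cc2)c(OC)c1.[O-]C(=O)C(F)(F)F | intermediate
8 | (2S,4R,6S)-2-[3-methoxy-4-(tosyloxy)phenyl]-6-nonyltetrahydro-2H-pyran-4-yl trifluoroacetate | CCCCCCCCC[C@H]1C[C@@H](OC(=O)C(F)(F)F)C[C@@H](c2ccc(OS(=O)(=O)c3ccc(C)cc3)c(OC)c2)O1 | intermediate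
9 | (2S,4R,6S)-2-(4-hydroxy-3-methoxyphenyl)-6-nonyltetrahydro-2H-pyran-4-ol | CCCCCCCCC[C@H]1C[C@@H](O)C[C@@H](c2ccc(O)c(OC)c2)O1 | intermediate
10 | (3S,5S)-1-(4-hydroxy-3-methoxyphenyl)tetradecane-3,5-diol | CCCCCCCCC[C@H](O)C[C@@H](O)CCc1ccc(O)c(OC)c1 | target

**Step count**

Total steps: 5. Longest linear sequence: 4 steps (1 → 3 → 8 → 9 → 10; the vanillin branch is equally long).

**Steps most likely to fail**

Step 3 (Prins cyclisation). The free alcohol and aldehyde could exchange side chains through hemiacetal exchange and 2-oxonia-Cope rearrangement, giving symmetrical tetrahydropyrans. The C5 configuration could also erode, or the ring cation could lose a proton instead of being captured. The fallback is a segment-coupling Prins that generates the same oxocarbenium ion with no free aldehyde or alcohol present; it sets out from 3 and 6 and comes back at 9. Aldehyde 6 would be oxidised (NaClO2, NaH2PO4, 2-methyl-2-butene, t-BuOH–H2O) to 3-methoxy-4-(tosyloxy)benzoic acid F1. Esterification with 3 (DCC, DMAP, CH2Cl2) would give (S)-tridec-1-en-4-yl 3-methoxy-4-(tosyloxy)benzoate F2. Reductive acetylation (i-Bu2AlH, CH2Cl2, −78 °C; then Ac2O, pyridine, DMAP) would give the α-acetoxy ether F3 as a mixture at the acetal carbon. BF3·OEt2 with AcOH in CH2Cl2–hexane at 0 °C would then ionise the acetal acetate and should close the ring to (2S,4R,6S)-2-[3-methoxy-4-(tosyloxy)phenyl]-6-nonyltetrahydro-2H-pyran-4-yl acetate F4. The conditions of step 4 would remove acetate and tosylate from it to give 9.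

Step 5 (benzylic ring opening). A cyclic secondary benzylic ether may be cleaved only slowly on the palladium surface, and prolonged acid could start dehydration of the carbinols. The fallback replaces surface hydrogenolysis by ionic reduction; it sets out from 9 and comes back at 10. Et3SiH with BF3·OEt2 in CH2Cl2 at −20 → 0 °C should ionise the C1–O bond to the benzylic cation stabilised by the para-hydroxy group (a protonated quinone methide), which takes hydride from the silane. No new compound arises on the way (F0).

Step 1 (asymmetric allylation). Facial selectivity with a linear, enolisable aldehyde may be insufficient and turnover of the titanium catalyst slow, and this step is the only source of absolute configuration. The fallback takes the stereocentre from the chiral pool; it does not set out from a numbered compound but from commercial (S)-epichlorohydrin (ClC[C@@H]1CO1), replacing 1 and 2, and it comes back at 3. Octylmagnesium bromide (C8H17MgBr) with CuI (cat.) in THF at −40 °C would open the epoxide at its CH2 terminus to (S)-1-chloroundecan-2-ol F5. NaOH in Et2O–H2O would close this to (S)-2-nonyloxirane F6. Vinylmagnesium bromide (CH2=CHMgBr) with CuI (cat.) in THF at −30 °C would open F6 at CH2 to give 3, the stereocentre never being touched.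

**Further compounds**

F1 | step 3 | 3-methoxy-4-(tosyloxy)benzoic acid | O=C(O)c1ccc(OS(=O)(=O)c2ccc(C)cc2)c(OC)c1
F2 | step 3 | (S)-tridec-1-en-4-yl 3-methoxy-4-(tosyloxy)benzoate | CCCCCCCCC[C@@H](CC=C)OC(=O)c1ccc(OS(=O)(=O)c2ccc(C)cc2)c(OC)c1
F3 | step 3 | acetoxy[3-methoxy-4-(tosyloxy)phenyl]methyl (S)-tridec-1-en-4-yl ether (α-acetoxy ether, mixture at the acetal carbon) | CCCCCCCCC[C@@H](CC=C)OC(OC(C)=O)c1ccc(OS(=O)(=O)c2ccc(C)cc2)c(OC)c1
F4 | step 3 | (2S,4R,6S)-2-[3-methoxy-4-(tosyloxy)phenyl]-6-nonyltetrahydro-2H-pyran-4-yl acetate | CCCCCCCCC[C@H]1C[C@@H](OC(C)=O)C[C@@H](c2ccc(OS(=O)(=O)c3ccc(C)cc3)c(OC)c2)O1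
F0 | step 5 | none | none
F5 | step 1 | (S)-1-chloroundecan-2-ol | CCCCCCCCC[C@H](O)CCl
F6 | step 1 | (S)-2-nonyloxirane | CCCCCCCCC[C@H]1CO1
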